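**Retrosynthetic overview**
1. Target 18 comes from its pentabenzyl ether 17 by global O-debenzylation (last step).
2. 17 is cut at the CH2–aryl bond of ring D: primary alkyl iodide 13 plus aryl bromide 15 (sp3–sp2 Negishi coupling).
3. 13 comes from the (R)-3,3-diarylpropanoate 10, made by Rh/(S)-BINAP 1,4-addition of arylboronic acid 9 (ring A) to cinnamate 8; this sets the only stereocentre of the target.
4. 8 comes from aryl bromide 6 by a Heck reaction. 6 comes from chalcone 5 by an ene-reductase C=C reduction that keeps C–Br and O–Bn, and 5 from aldehyde 2 plus acetophenone 3 (Claisen–Schmidt).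
5. No ring is built: the four benzene rings are bought and joined in the order B, C, A, D.

Assumption: the target is the (R)-enantiomer as drawn (CIP order at the stereocentre: dioxygenated ring B > 4-oxyphenyl ring A > CH2 > H); auxiliary reagents (BnBr, bases, hydrides, catalysts) are named in the steps but not numbered.

**Step 1**
Reactants: 1 5-bromo-2,4-dihydroxybenzaldehyde
Product: 2 2,4-bis(benzyloxy)-5-bromobenzaldehyde
Conditions: BnBr (2.3 equiv), K2CO3 (2.5 equiv), DMF, 60 °C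
Reagents that add atoms: benzyl bromide, BrCc1ccccc1
Why: Williamson ether synthesis; both phenoxides are benzylated by SN2, and DMF at 60 °C also alkylates the chelated 2-OH.

**Step 2**
Reactants: 2 2,4-bis(benzyloxy)-5-bromobenzaldehyde; 3 1-[4-(benzyloxy)phenyl]ethanone
Product: 5 (E)-3-[2,4-bis(benzyloxy)-5-bromophenyl]-1-[4-(benzyloxy)phenyl]prop-2-en-1-one, via aldol adduct 4 (not isolated)
Conditions: KOH (0.5 equiv, 40% aq.), EtOH/THF, rt
Reagents that add atoms: none
Why: Claisen–Schmidt condensation; aldehyde 2 has no α-hydrogen, and the racemic aldol adduct dehydrates by E1cB to the conjugated (E)-enone, which erases its transient stereocentre.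

**Step 3**
Reactants: 5 (E)-3-[2,4-bis(benzyloxy)-5-bromophenyl]-1-[4-(benzyloxy)phenyl]prop-2-en-1-one
Product: 6 3-[2,4-bis(benzyloxy)-5-bromophenyl]-1-[4-(benzyloxy)phenyl]propan-1-one
Conditions: ene-reductase (Old Yellow Enzyme family, best hit of a panel), NAD+ (cat.), HCO2Na, formate dehydrogenase, KPi buffer pH 7.0/DMSO 4:1, 30 °C
Reagents that add atoms: none
Why: Biocatalytic conjugate reduction; the flavin-dependent ene-reductase puts hydride on C-β and a proton on C-α of the activated enone only, so the C–Br bond, the benzyl ethers and the ketone, which H2/Pd would attack, stay intact (no stereocentre is formed).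

**Step 4**
Reactants: 6 3-[2,4-bis(benzyloxy)-5-bromophenyl]-1-[4-(benzyloxy)phenyl]propan-1-one; 7 tert-butyl acrylate
Product: 8 tert-butyl (E)-3-{2,4-bis(benzyloxy)-5-[3-(4-(benzyloxy)phenyl)-3-oxopropyl]phenyl}acrylate
Conditions: Pd2(dba)3 (1.5 mol %), [HP(t-Bu)3]BF4 (6 mol %), Cy2NMe, 1,4-dioxane, 90 °C
Reagents that add atoms: none
Why: Mizoroki–Heck reaction; the bulky electron-rich phosphine allows oxidative addition into the electron-rich aryl bromide, and syn-insertion/β-hydride elimination give the (E)-cinnamate while the ketone is inert under the amine base.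

**Step 5**
Reactants: 8 tert-butyl (E)-3-{2,4-bis(benzyloxy)-5-[3-(4-(benzyloxy)phenyl)-3-oxopropyl]phenyl}acrylate; 9 [4-(benzyloxy)phenyl]boronic acid
Product: 10 tert-butyl (3R)-3-[4-(benzyloxy)phenyl]-3-{2,4-bis(benzyloxy)-5-[3-(4-(benzyloxy)phenyl)-3-oxopropyl]phenyl}propanoate
Conditions: [Rh(OH)((S)-BINAP)]2 (2.5 mol %), 9 (3 equiv), 1,4-dioxane/H2O 10:1, 60 °C
Reagents that add atoms: none
Why: Hayashi–Miyaura Rh-catalysed asymmetric 1,4-addition; by the established model the aryl–Rh/(S)-BINAP species binds the α-Si face of the (E)-enoate and transfers the aryl to C-3 on that face, which gives the (R) centre, and the saturated ketone does not react.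

**Step 6**
Reactants: 10 tert-butyl (3R)-3-[4-(benzyloxy)phenyl]-3-{2,4-bis(benzyloxy)-5-[3-(4-(benzyloxy)phenyl)-3-oxopropyl]phenyl}propanoate
Product: 11 (3R)-3-[4-(benzyloxy)phenyl]-3-{2,4-bis(benzyloxy)-5-[3-(4-(benzyloxy)phenyl)-3-hydroxypropyl]phenyl}propan-1-ol (both carbinol epimers)
Conditions: LiAlH4 (3 equiv), THF, 0 °C to rt; H2O/NaOH work-up
Reagents that add atoms: none
Why: Hydride reduction of the ester to the primary alcohol; the ketone is reduced as well on purpose (it is restored in step 7), and the non-acidic diarylmethine stereocentre is not touched.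

**Step 7**
Reactants: 11 (3R)-3-[4-(benzyloxy)phenyl]-3-{2,4-bis(benzyloxy)-5-[3-(4-(benzyloxy)phenyl)-3-hydroxypropyl]phenyl}propan-1-ol
Product: 12 3-{2,4-bis(benzyloxy)-5-[(1R)-1-(4-(benzyloxy)phenyl)-3-hydroxypropyl]phenyl}-1-[4-(benzyloxy)phenyl]propan-1-one
Conditions: activated MnO2 (15 equiv), CH2Cl2, rt
Reagents that add atoms: none
Why: Chemoselective benzylic oxidation; MnO2 oxidises only the activated aryl carbinol back to the ketone and leaves the unactivated primary alcohol, which also removes the undefined carbinol centre.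

**Step 8**
Reactants: 12 3-{2,4-bis(benzyloxy)-5-[(1R)-1-(4-(benzyloxy)phenyl)-3-hydroxypropyl]phenyl}-1-[4-(benzyloxy)phenyl]propan-1-one
Product: 13 3-{2,4-bis(benzyloxy)-5-[(1R)-1-(4-(benzyloxy)phenyl)-3-iodopropyl]phenyl}-1-[4-(benzyloxy)phenyl]propan-1-one
Conditions: I2, PPh3, imidazole, CH2Cl2, 0 °C to rt
Reagents that add atoms: iodine, II
Why: Appel reaction; the alkoxyphosphonium ion is displaced by iodide in an SN2 step at the primary carbon, two bonds away from the stereocentre.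

**Step 9**
Reactants: 14 4-bromo-3-methoxyphenol
Product: 15 4-(benzyloxy)-1-bromo-2-methoxybenzene
Conditions: BnBr (1.1 equiv), K2CO3, acetone, reflux
Reagents that add atoms: benzyl bromide, BrCc1ccccc1
Why: Williamson ether synthesis on the only free phenol; it gives the ring D coupling partner with the methyl ether already in place.

**Step 10**
Reactants: 13 3-{2,4-bis(benzyloxy)-5-[(1R)-1-(4-(benzyloxy)phenyl)-3-iodopropyl]phenyl}-1-[4-(benzyloxy)phenyl]propan-1-one; 15 4-(benzyloxy)-1-bromo-2-methoxybenzene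
Product: 17 3-{2,4-bis(benzyloxy)-5-[(1R)-3-(4-(benzyloxy)-2-methoxyphenyl)-1-(4-(benzyloxy)phenyl)propyl]phenyl}-1-[4-(benzyloxy)phenyl]propan-1-one, via alkylzinc iodide 16 (not isolated)
Conditions: Zn dust (I2-activated), LiCl, THF, 40 °C; then 15 (1.3 equiv), Pd(OAc)2 (3 mol %), SPhos (6 mol %), THF, 50 °C
Reagents that add atoms: none
Why: Negishi sp3–sp2 cross-coupling; direct zinc insertion gives a ketone-tolerant primary alkylzinc, and Pd/SPhos makes reductive elimination faster than β-hydride elimination, with the stereocentre γ to zinc unaffected.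

**Step 11**
Reactants: 17 3-{2,4-bis(benzyloxy)-5-[(1R)-3-(4-(benzyloxy)-2-methoxyphenyl)-1-(4-(benzyloxy)phenyl)propyl]phenyl}-1-[4-(benzyloxy)phenyl]propan-1-one
Product: 18 3-{2,4-dihydroxy-5-[(1R)-3-(4-hydroxy-2-methoxyphenyl)-1-(4-hydroxyphenyl)propyl]phenyl}-1-(4-hydroxyphenyl)propan-1-one
Conditions: H2 (1 atm), 10% Pd/C, EtOAc/MeOH 1:1, rt, stopped when uptake ends
Reagents that add atoms: none
Why: Catalytic hydrogenolysis of the five benzyl ethers under neutral conditions; the aryl methyl ether, the aryl ketone and the C–H stereocentre are stable at 1 atm and rt.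

**Compound list**
1 | 5-bromo-2,4-dihydroxybenzaldehyde | O=Cc1cc(Br)c(O)cc1O | starting material
2 | 2,4-bis(benzyloxy)-5-bromobenzaldehyde | O=Cc1cc(Br)c(OCc2ccccc2)cc1OCc1ccccc1 | intermediate
3 | 1-[4-(benzyloxy)phenyl]ethanone | CC(=O)c1ccc(OCc2ccccc2)cc1 | starting material
4 | 3-[2,4-bis(benzyloxy)-5-bromophenyl]-1-[4-(benzyloxy)phenyl]-3-hydroxypropan-1-one (racemic aldol adduct, not isolated) | O=C(CC(O)c1cc(Br)c(OCc2ccccc2)cc1OCc1ccccc1)c1ccc(OCc2ccccc2)cc1 | intermediate
5 | (E)-3-[2,4-bis(benzyloxy)-5-bromophenyl]-1-[4-(benzyloxy)phenyl]prop-2-en-1-one | O=C(/C=C/c1cc(Br)c(OCc2ccccc2)cc1OCc1ccccc1)c1ccc(OCc2ccccc2)cc1 | intermediate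
6 | 3-[2,4-bis(benzyloxy)-5-bromophenyl]-1-[4-(benzyloxy)phenyl]propan-1-one | O=C(CCc1cc(Br)c(OCc2ccccc2)cc1OCc1ccccc1)c1ccc(OCc2ccccc2)cc1 | intermediate
7 | tert-butyl acrylate | C=CC(=O)OC(C)(C)C | starting material
8 | tert-butyl (E)-3-{2,4-bis(benzyloxy)-5-[3-(4-(benzyloxy)phenyl)-3-oxopropyl]phenyl}acrylate | CC(C)(C)OC(=O)/C=C/c1cc(CCC(=O)c2ccc(OCc3ccccc3)cc2)c(OCc2ccccc2)cc1OCc1ccccc1 | intermediate
9 | [4-(benzyloxy)phenyl]boronic acid | OB(O)c1ccc(OCc2ccccc2)cc1 | starting material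
10 | tert-butyl (3R)-3-[4-(benzyloxy)phenyl]-3-{2,4-bis(benzyloxy)-5-[3-(4-(benzyloxy)phenyl)-3-oxopropyl]phenyl}propanoate | CC(C)(C)OC(=O)C[C@H](c1ccc(OCc2ccccc2)cc1)c1cc(CCC(=O)c2ccc(OCc3ccccc3)cc2)c(OCc2ccccc2)cc1OCc1ccccc1 | intermediate
11 | (3R)-3-[4-(benzyloxy)phenyl]-3-{2,4-bis(benzyloxy)-5-[3-(4-(benzyloxy)phenyl)-3-hydroxypropyl]phenyl}propan-1-ol (both carbinol epimers) | OCC[C@H](c1ccc(OCc2ccccc2)cc1)c1cc(CCC(O)c2ccc(OCc3ccccc3)cc2)c(OCc2ccccc2)cc1OCc1ccccc1 | intermediate
12 | 3-{2,4-bis(benzyloxy)-5-[(1R)-1-(4-(benzyloxy)phenyl)-3-hydroxypropyl]phenyl}-1-[4-(benzyloxy)phenyl]propan-1-one | OCC[C@H](c1ccc(OCc2ccccc2)cc1)c1cc(CCC(=O)c2ccc(OCc3ccccc3)cc2)c(OCc2ccccc2)cc1OCc1ccccc1 | intermediate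
13 | 3-{2,4-bis(benzyloxy)-5-[(1R)-1-(4-(benzyloxy)phenyl)-3-iodopropyl]phenyl}-1-[4-(benzyloxy)phenyl]propan-1-one | ICC[C@H](c1ccc(OCc2ccccc2)cc1)c1cc(CCC(=O)c2ccc(OCc3ccccc3)cc2)c(OCc2ccccc2)cc1OCc1ccccc1 | intermediate
14 | 4-bromo-3-methoxyphenol | COc1cc(O)ccc1Br | starting material
15 | 4-(benzyloxy)-1-bromo-2-methoxybenzene | COc1cc(OCc2ccccc2)ccc1Br | intermediate
16 | {(3R)-3-[4-(benzyloxy)phenyl]-3-[2,4-bis(benzyloxy)-5-(3-(4-(benzyloxy)phenyl)-3-oxopropyl)phenyl]propyl}zinc iodide (not isolated) | I[Zn]CC[C@H](c1ccc(OCc2ccccc2)cc1)c1cc(CCC(=O)c2ccc(OCc3ccccc3)cc2)c(OCc2ccccc2)cc1OCc1ccccc1 | intermediate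
17 | 3-{2,4-bis(benzyloxy)-5-[(1R)-3-(4-(benzyloxy)-2-methoxyphenyl)-1-(4-(benzyloxy)phenyl)propyl]phenyl}-1-[4-(benzyloxy)phenyl]propan-1-one | COc1cc(OCc2ccccc2)ccc1CC[C@H](c1ccc(OCc2ccccc2)cc1)c1cc(CCC(=O)c2ccc(OCc3ccccc3)cc2)c(OCc2ccccc2)cc1OCc1ccccc1 | intermediate
18 | 3-{2,4-dihydroxy-5-[(1R)-3-(4-hydroxy-2-methoxyphenyl)-1-(4-hydroxyphenyl)propyl]phenyl}-1-(4-hydroxyphenyl)propan-1-one | COc1cc(O)ccc1CC[C@H](c1ccc(O)cc1)c1cc(CCC(=O)c2ccc(O)cc2)c(O)cc1O | target

**Count and risks**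
Total steps: 11. Longest linear sequence: 10 (steps 1–8, 10, 11); step 9 is a one-step side branch.

Most likely to fail, first: step 3. The tribenzylated chalcone is bulky and poorly water-soluble, so no ene-reductase of the panel may accept it at a useful rate. In that case the C=C bond is reduced chemically: starting from 5, Rh-catalysed 1,4-hydrosilylation (Et3SiH, 1 mol % RhCl(PPh3)3, toluene, 60 °C) gives the (Z)-triethylsilyl enol ether F1, which is hydrolysed (K2CO3, MeOH, rt) and comes back to the route at 6. Neither operation touches C–Br or O–Bn.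

Second: step 5. The electron-rich, ortho-substituted cinnamate 8 is a weak acceptor, so conversion or ee may be low. In that case the polarity of the addition is reversed. Starting from 6, Miyaura borylation (B2pin2, PdCl2(dppf), KOAc, dioxane, 90 °C) gives the aryl pinacol boronate F2. This is added with [Rh(OH)((R)-BINAP)]2 (KOH, dioxane/H2O, 60 °C) to tert-butyl (E)-3-[4-(benzyloxy)phenyl]acrylate F3, made by a Wittig reaction from 4-(benzyloxy)benzaldehyde and tert-butyl (triphenylphosphoranylidene)acetate. Because the two aryl groups have changed roles, the (R)-ligand now gives the same (R)-ester, and the fallback comes back to the route at 10 (step 4 is skipped).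

Third: step 10. Zinc insertion may be sluggish, and the alkylzinc can be lost by protonation or β-hydride elimination. In that case the two halides are joined without a preformed organometallic: starting from 13 and 15, Ni-catalysed reductive cross-electrophile coupling (NiI2·glyme, 4,4'-di-tert-butyl-2,2'-bipyridine, Mn powder, NaI, DMPU, 60 °C) tolerates the ketone and comes back to the route at 17. No new compound is made (F0).

**Further compounds**
F1 | step 3 | {[(1Z)-3-[2,4-bis(benzyloxy)-5-bromophenyl]-1-[4-(benzyloxy)phenyl]prop-1-en-1-yl]oxy}triethylsilane | CC[Si](CC)(CC)O/C(=C\Cc1cc(Br)c(OCc2ccccc2)cc1OCc1ccccc1)c1ccc(OCc2ccccc2)cc1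
F2 | step 5 | 3-[2,4-bis(benzyloxy)-5-(4,4,5,5-tetramethyl-1,3,2-dioxaborolan-2-yl)phenyl]-1-[4-(benzyloxy)phenyl]propan-1-one | CC1(C)OB(OC1(C)C)c1cc(CCC(=O)c2ccc(OCc3ccccc3)cc2)c(OCc2ccccc2)cc1OCc1ccccc1
F3 | step 5 | tert-butyl (E)-3-[4-(benzyloxy)phenyl]acrylate | CC(C)(C)OC(=O)/C=C/c1ccc(OCc2ccccc2)cc1
F0 | step 10 | none | none
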